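## Retrosynthetic overview

1. The target holds two trans-(3S,4S)-3,4-dibenzylbutyrolactones (C2 carbonyl, C3, C4, C5 = OCH2). They hang from benzylic carbons C7 (ring A) and C7' (ring B) of a ring A–O–ring B diaryl ether, and rings C and D are the veratryl arenes on C4 and C4'.
2. Feature used: in each half C7–C3–C4 is a three-carbon allyl span, so the C4–C5 bond stands in a [2,3] relation to an oxygen on C7. C7 is a former aldehyde carbon that can be made as one carbinol enantiomer, and C3 is epimerisable and follows C4.
3. Disconnections, backwards: C3 epimerisation and C7=C3 hydrogenation; both O1–C2 lactone bonds (MnO2 lactonisation); both C4–C5 bonds (double Wittig–Still rearrangement); both C7–C3 bonds (alkenyllithium plus dialdehyde); the ring A–O bond (SNAr).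
4. Ring order: the four arenes are bought and the diaryl ether is joined first (step 2). No ring closes in the key step, and both lactone rings close together in step 12.

Key step: step 10

Assumption 1: the SMILES is read as (3S,4S) in both lactones (trans), the mirror-image series of natural arctigenin, and all descriptors below follow from this.
Assumption 2: in the CBS reduction the α-branched, out-of-plane alkenyl residue of 14 is taken as the larger ketone substituent. The sense is to be checked by Mosher ester analysis, and the (S)-catalyst is used if it is reversed.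

## Route

Step 1
Reactants: 1 3,4-dihydroxy-5-methoxybenzaldehyde (5-hydroxyvanillin)
Product: 2 4-(benzyloxy)-3-hydroxy-5-methoxybenzaldehyde
Conditions: BnBr (1.0 equiv), Li2CO3, DMF, 50 °C
Reagents that add atoms: benzyl bromide, BrCc1ccccc1
Why: Williamson etherification under a weak base; the 4-OH is para to the formyl group and is the more acidic phenol, so only its phenoxide forms and takes the single equivalent of benzyl bromide, which leaves the 3-OH free for step 2.

Step 2
Reactants: 2 4-(benzyloxy)-3-hydroxy-5-methoxybenzaldehyde; 3 4-fluoro-3-methoxybenzaldehyde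
Product: 4 4-(benzyloxy)-3-(4-formyl-2-methoxyphenoxy)-5-methoxybenzaldehyde (diaryl ether dialdehyde)
Conditions: K2CO3, DMF, 110 °C
Reagents that add atoms: none
Why: SNAr; the fluorine of 3 is para to the formyl group, which stabilises the Meisenheimer adduct, so the phenoxide of 2 displaces fluoride and the two building blocks fix the substitution pattern of rings A and B, while neither aldehyde can enolise.

Step 3
Reactants: 5 propargyl alcohol; 6 3,4-dimethoxybenzyl chloride (veratryl chloride)
Product: 8 4-(3,4-dimethoxyphenyl)but-2-yn-1-ol, via dimagnesium alkynyl alkoxide 7 (not isolated)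
Conditions: EtMgBr (2.1 equiv), THF, 0 °C to rt; CuCl (10 mol%), then 6, 55 °C; then H2O
Reagents that add atoms: ethylmagnesium bromide, CC[Mg]Br (its MgBr appears only in 7)
Why: Copper-catalysed alkylation of an alkynyl Grignard reagent by a benzylic chloride; the second equivalent of EtMgBr masks the OH as a poorly nucleophilic magnesium alkoxide, so coupling takes place at the acetylide carbon.

Step 4
Reactants: 8 4-(3,4-dimethoxyphenyl)but-2-yn-1-ol
Product: 10 (E)-4-(3,4-dimethoxyphenyl)-2-iodobut-2-en-1-ol, via proximal vinylstannane 9 (not isolated)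
Conditions: Bu3SnH (slow addition), PdCl2(PPh3)2 (2 mol%), THF, rt; then I2, 0 °C; chromatography
Reagents that add atoms: tributyltin hydride, CCCC[SnH](CCCC)CCCC (tin only in 9); iodine, II
Why: Palladium-catalysed syn hydrostannation followed by iododestannylation with retention; the withdrawing CH2OH group directs tin to the adjacent alkyne carbon, syn addition places H cis to tin so that CH2OH and the veratryl CH2 end up cis, and the distal regioisomer is removed at the iodide stage.

Step 5
Reactants: 10 (E)-4-(3,4-dimethoxyphenyl)-2-iodobut-2-en-1-ol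
Product: 11 (E)-[4-(3,4-dimethoxyphenyl)-2-iodobut-2-enyloxy]triisopropylsilane
Conditions: TIPSCl, imidazole, DMF, rt
Reagents that add atoms: triisopropylsilyl chloride, CC(C)[Si](Cl)(C(C)C)C(C)C
Why: Standard silylation of a primary allylic alcohol; TIPS is chosen because it resists O-to-C migration in alkenyllithium 12 and O-to-O migration in the potassium alkoxides of step 9, and because its bulk on C3 raises the A1,2 strain exploited in step 10.

Step 6
Reactants: 11 (E)-vinyl iodide TIPS ether (2.6 equiv); 4 diaryl ether dialdehyde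
Product: 13 diaryl ether bis[(E)-1-aryl-4-(3,4-dimethoxyphenyl)-2-(triisopropylsilyloxymethyl)but-2-en-1-ol] as a mixture of C7/C7' epimers, via alkenyllithium 12 (not isolated)
Conditions: t-BuLi (2 equiv per iodide), Et2O, −78 °C; then 4, THF, −78 °C; then H2O
Reagents that add atoms: tert-butyllithium, [Li]C(C)(C)C (lithium only in 12)
Why: Iodine–lithium exchange keeps the alkene geometry and the alkenyllithium adds 1,2 to both non-enolisable aldehydes, forming both C7–C3 bonds; the two carbinol centres arise without control and are reset in steps 7 and 8.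

Step 7
Reactants: 13 bis-allylic alcohol (epimer mixture)
Product: 14 diaryl ether bis[(E)-aryl enone], each unit ArC(=O)–C(CH2OTIPS)=CH–CH2(3,4-dimethoxyphenyl)
Conditions: Dess–Martin periodinane (2.5 equiv), CH2Cl2, 0 °C to rt
Reagents that add atoms: none
Why: Dess–Martin oxidation under neutral conditions converts both benzylic allylic alcohols to ketones without shifting the alkene toward the veratryl ring and without affecting the silyl or benzyl ethers.

Step 8
Reactants: 14 bis-enone
Product: 15 diaryl ether (7S,7'S)-bis[(1S,2E)-1-aryl-4-(3,4-dimethoxyphenyl)-2-(triisopropylsilyloxymethyl)but-2-en-1-ol]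
Conditions: (R)-2-methyl-CBS-oxazaborolidine (20 mol% per ketone), catecholborane (3 equiv), toluene, −78 °C; then H2O
Reagents that add atoms: none
Why: CBS reduction; each ketone binds the catalyst boron through the lone pair anti to the bulkier α-branched alkenyl group and receives hydride on its Re face, which sets (S) at C7 and C7' independently under catalyst control, while catecholborane at low temperature avoids hydroboration and 1,4-reduction.

Step 9
Reactants: 15 (7S,7'S)-bis-allylic alcohol; 16 tributyl(iodomethyl)stannane (2.6 equiv)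
Product: 17 diaryl ether bis[(S)-benzylic (E)-allylic tributylstannylmethyl ether] with CH2OTIPS on each C3
Conditions: KH (3 equiv), 18-crown-6 (cat.), THF, 0 °C to rt
Reagents that add atoms: none
Why: Williamson-type O-alkylation of the potassium alkoxides by the reactive α-stannyl iodide, the usual entry to Wittig–Still substrates; the C7–O bonds are not broken, so both (S) centres are kept.

Step 10
Reactants: 17 bis(stannylmethyl ether)
Product: 19 diaryl ether bis[(2S,3E)-4-aryl-2-(3,4-dimethoxybenzyl)-3-(triisopropylsilyloxymethyl)but-3-en-1-ol], via bis(oxymethyllithium) 18 (not isolated)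
Conditions: n-BuLi (2.5 equiv), THF, −78 °C; then H2O
Reagents that add atoms: n-butyllithium, [Li]CCCC (lithium only in 18)
Why: Tin–lithium exchange turns each O–CH2–SnBu3 into O–CH2–Li, and each carbanion bonds to C4 while the C7–O bond breaks, a concerted suprafacial [2,3]-sigmatropic shift through a five-membered envelope (Wittig–Still rearrangement of stannylmethyl ethers of 2-substituted secondary allylic alcohols, run here at both ends of the diaryl ether). No ring closes; two C4–C5 bonds and two stereocentres form, and each alkene moves to C7=C3. C4 is controlled by the (S)-carbinol C7: with the C7–O bond perpendicular to the alkene plane the aryl group takes the inside position, where it meets only the C4–H of the (E)-alkene, because the outside position would press it against CH2OTIPS on C3 (A1,2 strain), and from this conformer the oxymethyl carbon reaches the alkene face that gives (4S). The same conformer leaves the aryl group cis to C4 in the new alkene, so leakage through the aryl-outside conformer gives the (4R) centre together with the other alkene geometry and can be removed as a geometric isomer. The step needs the [2,3] shift to outrun the [1,2] shift and deprotonation at C7–H, which the low temperature, the fast exchange and the short-lived primary carbanion should secure. Silyl migration between the two oxygens after the shift would be harmless, since step 12 selects the allylic CH2OH whichever oxygen carried silicon.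

Step 11
Reactants: 19 bis(mono-TIPS diol)
Product: 20 diaryl ether bis[(2E,3S)-2-(arylmethylidene)-3-(3,4-dimethoxybenzyl)butane-1,4-diol] (tetraol)
Conditions: TBAF (3 equiv), THF, rt
Reagents that add atoms: none
Why: Fluoride-induced Si–O cleavage frees both allylic alcohols under conditions that leave the benzyl ether, the alkenes and C4 untouched.

Step 12
Reactants: 20 tetraol
Product: 23 diaryl ether bis[(3E,4S)-3-(arylmethylidene)-4-(3,4-dimethoxybenzyl)oxolan-2-one], via bis(hydroxy enal) 21 (not isolated), via bis-lactol 22 (not isolated)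
Conditions: activated MnO2 (large excess), CH2Cl2, rt
Reagents that add atoms: none
Why: Chemoselective allylic oxidation with MnO2; only the cinnamyl-type CH2OH at C2 is oxidised, the C5 hydroxyl adds to the enal (5-exo-trig) and the allylic lactol is oxidised again, so both lactone rings close with the carbonyl at C2 and the stable alkene geometry (aryl trans to C=O) is kept.

Step 13
Reactants: 23 bis(benzylidene lactone)
Product: 24 (3R,4S,3'R,4'S)-bis(cis-3,4-dibenzylbutyrolactone) with free ring B phenol (expected main isomer)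
Conditions: H2 (1 atm), 10% Pd/C, EtOAc–EtOH, rt
Reagents that add atoms: none
Why: Heterogeneous hydrogenation adds hydrogen to each C7=C3 alkene from the face opposite the C4 veratryl group, which should give mainly the cis lactones, and the same catalyst hydrogenolyses the benzyl ether; the C3 configuration is corrected in step 14.

Step 14
Reactants: 24 bis(cis-lactone)
Product: 25 target, (3S,4S,3'S,4'S)-bis(trans-lactone) CNP0183104.1
Conditions: DBU (4 equiv), toluene, 100 °C, Ar
Reagents that add atoms: none
Why: Base-mediated epimerisation through the lactone enolate under thermodynamic control; C3 is the only acidic stereocentre and the trans-3,4-dibenzyl arrangement is the more stable, so (4S) dictates (3S) in both rings, and excess base allows for the equivalent taken up by the phenol.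

## Compound list

1 | 3,4-dihydroxy-5-methoxybenzaldehyde | COc1cc(C=O)cc(O)c1O | starting material
2 | 4-(benzyloxy)-3-hydroxy-5-methoxybenzaldehyde | COc1cc(C=O)cc(O)c1OCc1ccccc1 | intermediate
3 | 4-fluoro-3-methoxybenzaldehyde | COc1cc(C=O)ccc1F | starting material
4 | 4-(benzyloxy)-3-(4-formyl-2-methoxyphenoxy)-5-methoxybenzaldehyde | O=Cc1ccc(Oc2cc(C=O)cc(OC)c2OCc2ccccc2)c(OC)c1 | intermediate
5 | propargyl alcohol | C#CCO | starting material
6 | 3,4-dimethoxybenzyl chloride | COc1ccc(CCl)cc1OC | starting material
7 | bromomagnesium 3-(bromomagnesio)prop-2-ynoxide | Br[Mg]C#CCO[Mg]Br | intermediate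
8 | 4-(3,4-dimethoxyphenyl)but-2-yn-1-ol | OCC#CCc1ccc(OC)c(OC)c1 | intermediate
9 | (E)-4-(3,4-dimethoxyphenyl)-2-(tributylstannyl)but-2-en-1-ol | CCCC[Sn](CCCC)(CCCC)/C(CO)=C/Cc1ccc(OC)c(OC)c1 | intermediate
10 | (E)-4-(3,4-dimethoxyphenyl)-2-iodobut-2-en-1-ol | I/C(CO)=C/Cc1ccc(OC)c(OC)c1 | intermediate
11 | (E)-[4-(3,4-dimethoxyphenyl)-2-iodobut-2-enyloxy]triisopropylsilane | I/C(CO[Si](C(C)C)(C(C)C)C(C)C)=C/Cc1ccc(OC)c(OC)c1 | intermediate
12 | alkenyllithium from 11 (Li trans to the veratryl CH2) | [Li]/C(CO[Si](C(C)C)(C(C)C)C(C)C)=C/Cc1ccc(OC)c(OC)c1 | intermediate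
13 | bis[(E)-allylic alcohol], C7/C7' epimer mixture | c1(C(O)/C(CO[Si](C(C)C)(C(C)C)C(C)C)=C/Cc2ccc(OC)c(OC)c2)ccc(Oc2cc(C(O)/C(CO[Si](C(C)C)(C(C)C)C(C)C)=C/Cc3ccc(OC)c(OC)c3)cc(OC)c2OCc2ccccc2)c(OC)c1 | intermediate
14 | bis[(E)-aryl enone] | c1(C(=O)/C(CO[Si](C(C)C)(C(C)C)C(C)C)=C/Cc2ccc(OC)c(OC)c2)ccc(Oc2cc(C(=O)/C(CO[Si](C(C)C)(C(C)C)C(C)C)=C/Cc3ccc(OC)c(OC)c3)cc(OC)c2OCc2ccccc2)c(OC)c1 | intermediate
15 | (7S,7'S)-bis[(E)-allylic alcohol] | c1([C@H](O)/C(CO[Si](C(C)C)(C(C)C)C(C)C)=C/Cc2ccc(OC)c(OC)c2)ccc(Oc2cc([C@H](O)/C(CO[Si](C(C)C)(C(C)C)C(C)C)=C/Cc3ccc(OC)c(OC)c3)cc(OC)c2OCc2ccccc2)c(OC)c1 | intermediate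
16 | tributyl(iodomethyl)stannane | CCCC[Sn](CI)(CCCC)CCCC | starting material
17 | (7S,7'S)-bis(tributylstannylmethyl ether), key-step precursor | c1([C@H](OC[Sn](CCCC)(CCCC)CCCC)/C(CO[Si](C(C)C)(C(C)C)C(C)C)=C/Cc2ccc(OC)c(OC)c2)ccc(Oc2cc([C@H](OC[Sn](CCCC)(CCCC)CCCC)/C(CO[Si](C(C)C)(C(C)C)C(C)C)=C/Cc3ccc(OC)c(OC)c3)cc(OC)c2OCc2ccccc2)c(OC)c1 | intermediate
18 | (7S,7'S)-bis(lithiomethyl ether) | c1([C@H](OC[Li])/C(CO[Si](C(C)C)(C(C)C)C(C)C)=C/Cc2ccc(OC)c(OC)c2)ccc(Oc2cc([C@H](OC[Li])/C(CO[Si](C(C)C)(C(C)C)C(C)C)=C/Cc3ccc(OC)c(OC)c3)cc(OC)c2OCc2ccccc2)c(OC)c1 | intermediate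
19 | (4S,4'S)-bis[(E)-2-arylmethylidene-3-veratrylbutane-1,4-diol 1-TIPS ether], key-step product | c1(/C=C(/CO[Si](C(C)C)(C(C)C)C(C)C)[C@@H](CO)Cc2ccc(OC)c(OC)c2)ccc(Oc2cc(/C=C(/CO[Si](C(C)C)(C(C)C)C(C)C)[C@@H](CO)Cc3ccc(OC)c(OC)c3)cc(OC)c2OCc2ccccc2)c(OC)c1 | intermediate
20 | (4S,4'S)-tetraol | c1(/C=C(/CO)[C@@H](CO)Cc2ccc(OC)c(OC)c2)ccc(Oc2cc(/C=C(/CO)[C@@H](CO)Cc3ccc(OC)c(OC)c3)cc(OC)c2OCc2ccccc2)c(OC)c1 | intermediate
21 | (4S,4'S)-bis(hydroxy enal) | c1(/C=C(/C=O)[C@@H](CO)Cc2ccc(OC)c(OC)c2)ccc(Oc2cc(/C=C(/C=O)[C@@H](CO)Cc3ccc(OC)c(OC)c3)cc(OC)c2OCc2ccccc2)c(OC)c1 | intermediate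
22 | (4S,4'S)-bis-lactol (C2 epimers) | c1(/C=C2/C(O)OC[C@H]2Cc2ccc(OC)c(OC)c2)ccc(Oc2cc(/C=C3/C(O)OC[C@H]3Cc3ccc(OC)c(OC)c3)cc(OC)c2OCc2ccccc2)c(OC)c1 | intermediate
23 | (3E,4S,3'E,4'S)-bis(benzylidene lactone) | c1(/C=C2/C(=O)OC[C@H]2Cc2ccc(OC)c(OC)c2)ccc(Oc2cc(/C=C3/C(=O)OC[C@H]3Cc3ccc(OC)c(OC)c3)cc(OC)c2OCc2ccccc2)c(OC)c1 | intermediate
24 | (3R,4S,3'R,4'S)-bis(cis-lactone), free phenol | COc1ccc(C[C@@H]2COC(=O)[C@@H]2Cc2ccc(Oc3cc(C[C@H]4C(=O)OC[C@H]4Cc4ccc(OC)c(OC)c4)cc(OC)c3O)c(OC)c2)cc1OC | intermediate
25 | CNP0183104.1, (3S,4S,3'S,4'S) | COc1ccc(C[C@@H]2COC(=O)[C@H]2Cc2ccc(Oc3cc(C[C@@H]4C(=O)OC[C@H]4Cc4ccc(OC)c(OC)c4)cc(OC)c3O)c(OC)c2)cc1OC | target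

## Step count and risks

Total step count: 14. Longest linear sequence: 12 steps (steps 3 to 14, from 5 and 6).

**Step 10.**
- **Risk:** the migrating carbon C7 is both benzylic and allylic. A [1,2] shift through the radical pair, proton abstraction at C7–H, or leakage through the aryl-outside conformer could therefore erode the transfer at either end of the molecule.

**Step 8.**
- **Risk:** the catalyst may discriminate poorly between two sp2 ketone substituents, so enantioface selectivity could be low. Any error at one centre gives a diastereomer whose stereocentres are far apart and which is hard to separate.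
- **Fallback:** it sets out from 4 and 12 (made from 11 as in step 6), sets the carbinols in the C–C bond-forming event itself, and comes back at 15, so steps 7 and 8 drop out.
  - 12 is transmetalated with ZnBr2 and then n-BuLi to the alkenyl(butyl)zinc F1.
  - The lithium halides are masked with N,N,N',N'-tetraethylethylenediamine.
  - F1 is added to 4 in toluene at 0 °C with (+)-3-exo-morpholinoisoborneol as catalyst. This is a catalytic asymmetric alkenylzinc addition to an aromatic aldehyde, in which the catalyst only has to tell H from aryl and should direct attack to the Re face.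

**Step 4.**
- **Risk:** both alkyne substituents are CH2 groups, so hydropalladation may show weak regiocontrol and give much of the distal stannane.
- **Fallback:** it sets out from 8, makes the regiochemistry substrate-directed, and comes back at 10.
  - n-BuLi converts 8 into its lithium alkoxide.
  - Cp2Zr(H)Cl in THF then adds syn, with zirconium guided by the alkoxide to the adjacent alkyne carbon, to give the alkenylzirconocene chloride F2.
  - I2 cleaves the C–Zr bond with retention.

Further compounds
F1 | step 8 | alkenyl(butyl)zinc from 12 | CCCC[Zn]/C(CO[Si](C(C)C)(C(C)C)C(C)C)=C/Cc1ccc(OC)c(OC)c1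
F2 | step 4 | alkenylzirconocene chloride, lithium alkoxide | [Li]OC/C(=C\Cc1ccc(OC)c(OC)c1)[Zr](Cl)(C1C=CC=C1)C1C=CC=C1
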